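The east run was what I had when dusk, noon and winter came up: 5.5 mM of substrate under gas phase held at 3 mM, followed as target in percent of the charge.

| setting | east | dusk | noon | winter |
|---|---|---|---|---|
| substrate | 5.5 mM | 5.0 mM | 10 mM | 20 mM |
| gas phase | 3 mM (held) | 3.0 mM (held) | 3.0 mM (held) | 3.0 mM (held) |
| remark | run made earlier |  |  |  |
| time |  | 25 h | 25 h | 25 h |

east run (percent of the substrate charged): time / h: target / % = 1.33: 2; 2.00: 5; 3.00: 9; 4.00: 7; 6.00: 14; 10.0: 22; 15.0: 31

(readings scatter by 1.5 percentage points)

- at the start none of the gas phase is in solution
- "hardly changes" means that all values lie within two and a half points (for a concentration: within two and a half percent of the largest)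

* [target] at the end for dusk, noon, winter, in this order
* the course of these numbers from the first flask to the last (falls all the way / falls, then rises / rises all the way / rises, then falls / hardly changes)

From the last reading, 31% after 15.0 h, I took a loss of 0.0247 h⁻¹ and from it 28.0 h as the apparent half-life of substrate: the time in which [substrate] halves if a steady level of gas phase in solution makes its loss pseudo-first-order and every substrate lost stands as target. It is a reading and carries the scatter of 1.5 percentage points.

I ran the flask slowly in my head. At first no gas phase is in solution, and I assumed that substrate must wait for it; the early reading of 2% at 1.33 h stands against 3.23% from the half-life, with that scatter on it. In the middle I took the entry of gas as the fast step, already steady, with substrate losing the same share each hour. By 25 h dusk then keeps 53.9% of its substrate. What is about to matter at the end is whether target survives, and the east readings stop 10.0 h short of that time.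

If the steady level does not depend on the charge, the share left is the same in each flask, and my [target] comes to 2.31 mM, 4.61 mM and 9.22 mM. The forecast gave 2.3 mM, 4.5 mM and 8.5 mM, course rises all the way, on the caution that “Saturation, or a gas-transfer limit, could hold these lower”. My winter figure stands higher than the forecast's.

At 25 h dusk held 1.82 mM, noon 3.58 mM and winter 6.84 mM, the course rises all the way.

    gas phase ⇌ dissolved gas, rate k1*(csat - [dissolved gas]) (kL = 0.430 h⁻¹)
    substrate + dissolved gas → target (k = 32.0 L mol⁻¹ h⁻¹)
    dissolved gas + target → over-reacted product (k = 32.0 L mol⁻¹ h⁻¹)
    2 dissolved gas → self-condensation product (k = 280 L mol⁻¹ h⁻¹)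

In dusk the half-life of target by its over-reaction with dissolved gas was 20 h at 25.0 h, shorter than my 28.0 h, and target was then made 1.18 times as fast as it was used up, each step taken net. Dusk had 43% of its substrate left against the 53.9% reckoned from 28.0 h, and winter, the third flask, had 51% left with 34.2% standing as target.

The numbers in the tables were generated by integration with made-up constants.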